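## Retrosynthetic overview

- The target comes from its bis(benzyl ether) by hydrogenolysis; the spiro-oxirane comes from face-selective epoxidation of a cis-2-aryl-4-arylmethyl-3-methylideneoxolane (last C–O bonds).
- Key step: the oxolane C(aryl)–O bond is made by catalyst-controlled dehydrative closure of a primary hydroxyl onto an aryl-stabilised allyl cation. This one event forms the ring, the exocyclic methylene and the aryl-bearing stereocentre.
- The open-chain diol comes from hydride reduction of an arylidene succinic half-ester that has been α-benzylated enantioselectively (sets the arylmethyl-bearing stereocentre).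
- The half-ester comes from a Stobbe condensation of O-benzylvanillin with di-tert-butyl succinate.
- Ring order: oxolane first, oxirane second.

Assumption: the tetramine antipode that gives the (R)-acid is taken to be (S,S) by analogy with arylacetic acids, the (R)-phosphoramide is taken as the matched catalyst, and the benzylic bromide and di-tert-butyl succinate are bought.

## Route

Step 1
Reactants: 1 4-(benzyloxy)-3-methoxybenzaldehyde; 2 di-tert-butyl succinate
Product: 3 (3E)-4-[4-(benzyloxy)-3-methoxyphenyl]-3-(tert-butoxycarbonyl)but-3-enoic acid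
Conditions: KOtBu (1.5 equiv), t-BuOH, reflux; then aq. HCl
Reagents that add atoms: none
Why: Stobbe condensation: the succinate enolate adds to the aldehyde and the adduct collapses irreversibly to the carboxylate of the (E)-alkylidene half-ester, leaving the CH2 next to the free acid as the only enolisable site for step 2 (no stereocentre; alkene geometry is irrelevant later).

Step 2
Reactants: 3 (3E)-4-[4-(benzyloxy)-3-methoxyphenyl]-3-(tert-butoxycarbonyl)but-3-enoic acid; 4 3-(benzyloxy)-4-methoxybenzyl bromide
Product: 6 (2R,3E)-2-{[3-(benzyloxy)-4-methoxyphenyl]methyl}-4-[4-(benzyloxy)-3-methoxyphenyl]-3-(tert-butoxycarbonyl)but-3-enoic acid, via dilithium enediolate 5 (not isolated)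
Conditions: (S,S)-N,N'-bis(1-phenyl-2-piperidin-1-ylethyl)propane-1,3-diamine (1.05 equiv), n-BuLi (4.0 equiv), THF, 0 °C; then 4, −78 °C; amine recovered by acid extraction
Reagents that add atoms: none
Why: Enantioselective enediolate alkylation directed by a chiral dilithium amide used as a recoverable, non-covalent auxiliary (established for arylacetic and β,γ-unsaturated acids): the extended enediolate reacts at its α-carbon inside the mixed aggregate, the benzylic bromide enters one face and sets the (R) centre, and the hindered tert-butyl ester is inert to the base.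

Step 3
Reactants: 6 (2R,3E)-2-{[3-(benzyloxy)-4-methoxyphenyl]methyl}-4-[4-(benzyloxy)-3-methoxyphenyl]-3-(tert-butoxycarbonyl)but-3-enoic acid
Product: 7 (2E,3R)-2-{[4-(benzyloxy)-3-methoxyphenyl]methylidene}-3-{[3-(benzyloxy)-4-methoxyphenyl]methyl}butane-1,4-diol
Conditions: LiAlH4 (3 equiv), THF, 0 °C to 20 °C; basic aqueous work-up
Reagents that add atoms: none
Why: Hydride reduction of the acid and of the conjugated ester (1,2-reduction) to the two primary alcohols; the stereocentre sits next to a carboxylate and is not epimerised, and the basic work-up protects the acid-labile cinnamyl alcohol.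

Step 4
Reactants: 7 (2E,3R)-2-{[4-(benzyloxy)-3-methoxyphenyl]methylidene}-3-{[3-(benzyloxy)-4-methoxyphenyl]methyl}butane-1,4-diol
Product: 9 (2R,4R)-2-[4-(benzyloxy)-3-methoxyphenyl]-4-{[3-(benzyloxy)-4-methoxyphenyl]methyl}-3-methylideneoxolane, via allyl cation 8 (not isolated)
Conditions: (R)-3,3'-bis(2,4,6-triisopropylphenyl)-1,1'-binaphthalene-2,2'-diyl N-triflylphosphoramide (5 mol %), 5 Å molecular sieves, toluene (0.01 M), −40 °C; quench with Et3N
Reagents that add atoms: none
Why: Proposed new method: chiral Brønsted-acid (counteranion-directed) dehydrative allylic cycloetherification with allylic transposition. The phosphoramide ionises the allylic hydroxyl to the 4-benzyloxyaryl-stabilised allyl cation, and its phosphoramidate counterion stays hydrogen-bonded to the remaining CH2OH and steers it onto the benzylic terminus in a 5-exo closure on the twisted benzyl-cation conformer (attack at the CH2 terminus would need a primary cation and a 5-endo path). The C–O bond, the ring and the exocyclic methylene therefore form together, and the new centre is (R), with aryl cis to the arylmethyl group (both pseudo-equatorial, reinforced by the matched chiral anion). The closest known reaction types are chiral N-triflylphosphoramide-catalysed intramolecular allylic substitution of diarylallyl alcohols by phenols to 2H-chromenes and chiral phosphoric acid additions to para-quinone methides.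

Step 5
Reactants: 9 (2R,4R)-2-[4-(benzyloxy)-3-methoxyphenyl]-4-{[3-(benzyloxy)-4-methoxyphenyl]methyl}-3-methylideneoxolane
Product: 10 (3S,4S,7S)-4-[4-(benzyloxy)-3-methoxyphenyl]-7-{[3-(benzyloxy)-4-methoxyphenyl]methyl}-1,5-dioxaspiro[2.4]heptane
Conditions: dimethyldioxirane (1.3 equiv, solution in acetone), CH2Cl2, −20 °C to 0 °C
Reagents that add atoms: dimethyldioxirane, CC1(C)OO1
Why: Electrophilic epoxidation by a neutral dioxirane (concerted oxygen transfer): the exocyclic 1,1-disubstituted alkene is attacked from the face opposite the cis aryl and arylmethyl groups, so the oxirane oxygen ends trans to both and the spiro centre is (S); the acid-free conditions spare the benzylic allylic ether.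

Step 6
Reactants: 10 (3S,4S,7S)-4-[4-(benzyloxy)-3-methoxyphenyl]-7-{[3-(benzyloxy)-4-methoxyphenyl]methyl}-1,5-dioxaspiro[2.4]heptane
Product: 11 5-{[(3S,4S,7S)-4-(4-hydroxy-3-methoxyphenyl)-1,5-dioxaspiro[2.4]heptan-7-yl]methyl}-2-methoxyphenol
Conditions: H2 (1 atm), Pd/C (10 wt % Pd), EtOAc, 20 °C, about 30 min, stopped at full conversion
Reagents that add atoms: none
Why: Catalytic hydrogenolysis of the two aryl benzyl ethers, which cleave much faster than the non-benzylic 2,2-disubstituted oxirane or the cyclic benzylic ether, frees both phenols without touching the three stereocentres.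

## Compound list

1 | 4-(benzyloxy)-3-methoxybenzaldehyde | O=Cc1ccc(OCc2ccccc2)c(OC)c1 | starting material
2 | di-tert-butyl succinate | CC(C)(C)OC(=O)CCC(=O)OC(C)(C)C | starting material
3 | (3E)-4-[4-(benzyloxy)-3-methoxyphenyl]-3-(tert-butoxycarbonyl)but-3-enoic acid | CC(C)(C)OC(=O)/C(CC(=O)O)=C/c1ccc(OCc2ccccc2)c(OC)c1 | intermediate
4 | 3-(benzyloxy)-4-methoxybenzyl bromide | BrCc1ccc(OC)c(OCc2ccccc2)c1 | starting material
5 | dilithium enediolate of 3 (alkene geometry undefined) | CC(C)(C)OC(=O)C(=Cc1ccc(OCc2ccccc2)c(OC)c1)C=C(O[Li])O[Li] | intermediate (not isolated)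
6 | (2R,3E)-2-{[3-(benzyloxy)-4-methoxyphenyl]methyl}-4-[4-(benzyloxy)-3-methoxyphenyl]-3-(tert-butoxycarbonyl)but-3-enoic acid | CC(C)(C)OC(=O)/C(=C/c1ccc(OCc2ccccc2)c(OC)c1)[C@@H](Cc1ccc(OC)c(OCc2ccccc2)c1)C(=O)O | intermediate
7 | (2E,3R)-2-{[4-(benzyloxy)-3-methoxyphenyl]methylidene}-3-{[3-(benzyloxy)-4-methoxyphenyl]methyl}butane-1,4-diol | OC/C(=C/c1ccc(OCc2ccccc2)c(OC)c1)[C@@H](Cc1ccc(OC)c(OCc2ccccc2)c1)CO | intermediate
8 | 1-aryl-2-substituted allyl cation from 7 (drawn as the benzylic cation, paired with the phosphoramidate) | C=C([CH+]c1ccc(OCc2ccccc2)c(OC)c1)[C@@H](Cc1ccc(OC)c(OCc2ccccc2)c1)CO | intermediate (not isolated)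
9 | (2R,4R)-2-[4-(benzyloxy)-3-methoxyphenyl]-4-{[3-(benzyloxy)-4-methoxyphenyl]methyl}-3-methylideneoxolane | COc1ccc(C[C@H]2CO[C@@H](c3ccc(OCc4ccccc4)c(OC)c3)C2=C)cc1OCc1ccccc1 | intermediate
10 | (3S,4S,7S)-4-[4-(benzyloxy)-3-methoxyphenyl]-7-{[3-(benzyloxy)-4-methoxyphenyl]methyl}-1,5-dioxaspiro[2.4]heptane | COc1ccc(C[C@H]2CO[C@@H](c3ccc(OCc4ccccc4)c(OC)c3)[C@@]23CO3)cc1OCc1ccccc1 | intermediate
11 | 5-{[(3S,4S,7S)-4-(4-hydroxy-3-methoxyphenyl)-1,5-dioxaspiro[2.4]heptan-7-yl]methyl}-2-methoxyphenol | COc1ccc(C[C@H]2CO[C@@H](c3ccc(O)c(OC)c3)[C@@]23CO3)cc1O | target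

## Step count and risks

Total step count: 6. Longest linear sequence: 6 (1 → 3 → 6 → 7 → 9 → 10 → 11).

Steps most likely to fail:

**Step 4 (proposed new step).** Risks are Friedel–Crafts closure of the cation onto the electron-rich arylmethyl ring (aryltetralin), acid-mediated drift to the conjugated 3-arylidene oxolane, and a low cis:trans ratio. The fallback uses known reactions only, sets out from 7 and returns at 9. Sharpless asymmetric epoxidation of the allylic alcohol of 7 (Ti(OiPr)4, L-(+)-diisopropyl tartrate, t-BuOOH, 4 Å sieves, CH2Cl2, −25 °C) gives, under reagent control, the (2S,3S)-epoxy diol F4. I2, PPh3 and imidazole turn both primary hydroxyls into iodides to give the epoxy diiodide F5. Zn dust in ethanol opens the iodomethyl oxirane reductively to the (R)-configured benzylic allylic alcohol F6, which already carries the exocyclic methylene. NaH in THF then closes the ring by 5-exo-tet displacement of the remaining primary iodide with retention at the carbinol carbon, which gives 9.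

**Step 2.** Risks are an insufficient enantiomeric ratio on this ester-bearing acid, attack of n-BuLi on the ester, or γ-alkylation. The fallback sets out from 3 and returns at 7, bypassing 6. Pivaloyl chloride and Et3N convert 3 into the mixed pivalic anhydride F1, which acylates lithiated (R)-4-benzyloxazolidin-2-one to give the N-acyl oxazolidinone F2. Its sodium (Z)-enolate (NaN(SiMe3)2, THF, −78 °C) is alkylated by 4 on the face opposite the auxiliary benzyl group to give the (R)-configured alkylated imide F3. LiAlH4 reduces the imide and the tert-butyl ester together to give 7.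

**Step 6.** Risks are hydrogenolytic opening of the oxirane or of the benzylic ring C–O bond before both benzyl ethers are gone. The fallback sets out from 9 and arrives at 11 without passing through 10. OsO4 with N-methylmorpholine N-oxide dihydroxylates the exocyclic alkene from the open face to give the diol F7 (tertiary hydroxyl trans to both ring substituents). TsCl in pyridine sulfonylates only the primary hydroxyl to give the monotosylate F8. H2 over Pd/C then removes both benzyl groups with no oxirane present to give the bisphenol hydroxy tosylate F9. K2CO3 in methanol closes the oxirane by displacement of tosylate by the tertiary alkoxide, with the same configuration at the spiro carbon as direct epoxidation, to give 11.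

## Further compounds

F1 | step 2 | mixed pivalic anhydride of 3 | CC(C)(C)OC(=O)/C(CC(=O)OC(=O)C(C)(C)C)=C/c1ccc(OCc2ccccc2)c(OC)c1
F2 | step 2 | (R)-4-benzyl-3-acyloxazolidin-2-one of 3 | CC(C)(C)OC(=O)/C(CC(=O)N1[C@H](Cc2ccccc2)COC1=O)=C/c1ccc(OCc2ccccc2)c(OC)c1
F3 | step 2 | F2 alkylated at the α-carbon with 4, new centre (R) | CC(C)(C)OC(=O)/C(=C/c1ccc(OCc2ccccc2)c(OC)c1)[C@@H](Cc1ccc(OC)c(OCc2ccccc2)c1)C(=O)N1[C@H](Cc2ccccc2)COC1=O
F4 | step 4 | (2S,3S)-epoxy diol from 7 (oxirane across the former alkene) | OC[C@@]1(O[C@H]1c1ccc(OCc2ccccc2)c(OC)c1)[C@@H](Cc1ccc(OC)c(OCc2ccccc2)c1)CO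
F5 | step 4 | epoxy diiodide (both CH2OH of F4 as CH2I, stereocentres untouched) | IC[C@@]1(O[C@H]1c1ccc(OCc2ccccc2)c(OC)c1)[C@@H](Cc1ccc(OC)c(OCc2ccccc2)c1)CI
F6 | step 4 | (R)-aryl carbinol with 2-methylidene and primary iodide (transposed allylic alcohol) | O[C@@H](c1ccc(OCc2ccccc2)c(OC)c1)C(=C)[C@@H](Cc1ccc(OC)c(OCc2ccccc2)c1)CI
F7 | step 6 | 3-hydroxy-3-(hydroxymethyl)oxolane diol from 9, tertiary OH trans to aryl and arylmethyl | COc1ccc(C[C@H]2CO[C@@H](c3ccc(OCc4ccccc4)c(OC)c3)[C@@]2(O)CO)cc1OCc1ccccc1
F8 | step 6 | primary monotosylate of F7 | COc1ccc(C[C@H]2CO[C@@H](c3ccc(OCc4ccccc4)c(OC)c3)[C@@]2(O)COS(=O)(=O)c2ccc(C)cc2)cc1OCc1ccccc1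
F9 | step 6 | debenzylated bisphenol hydroxy tosylate | COc1ccc(C[C@H]2CO[C@@H](c3ccc(O)c(OC)c3)[C@@]2(O)COS(=O)(=O)c2ccc(C)cc2)cc1O
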